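**Retrosynthetic overview**
- Feature: each arene carries OH at C1, the C7 side chain at C2, the biaryl bond at C4 and CH3 at C5. The six carbons CH3–C5–C4–C4′–C5′–CH3 are therefore hexa-2,4-diyne, and C6–C1(O)–C2(C7)–C3 is a 2-silyloxy-3-alkylbuta-1,3-diene.
- Disconnection: C3–C4 and C5–C6 in each ring by [4+2]. Target 13 ⇐ bis(aryl silyl ether) 12 ⇐ bis(cyclohexa-1,4-diene) 11 ⇐ 2 × diene 8 + diyne 9.
- Diene 8 ⇐ enone 6 ⇐ allylic alcohol 5 ⇐ α-methylene aldehyde 3 ⇐ (S)-citronellal 1. C3 of citronellal becomes C7; its C1 and C2 become arene C1 and C2.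
- Ring order: ring A closes on one triple bond (enyne 10), ring A′ on the other in the same flask; both rings are aromatised afterwards.

Key step: step 5

Remark: the biaryl axis has only two ortho methyl groups and is taken to rotate freely, so the two (S) centres at C7 and C7′ are the only stereochemical elements. Arene numbering throughout: C1 (O), C2 (side chain), C4 (biaryl bond), C5 (CH3), C7 (benzylic CH).

**Route**

Step 1
Reactants: 1 (S)-citronellal; 2 formaldehyde
Product: 3 (S)-3,7-dimethyl-2-methylideneoct-6-enal
Conditions: aq CH2O (37%), pyrrolidine (10 mol %), EtCO2H (10 mol %), i-PrOH, 45 °C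
Reagents that add atoms: formaldehyde, C=O
Why: Amine/acid-catalysed Mannich condensation–elimination (α-methylenation via the pyrrolidine enamine) acts only at C2; the C3 stereocentre is not enolisable, and the conditions should be too mild to move the new alkene into the tetrasubstituted position.

Step 2
Reactants: 3 (S)-3,7-dimethyl-2-methylideneoct-6-enal; 4 methylmagnesium bromide
Product: 5 (4S)-4,8-dimethyl-3-methylidenenon-7-en-2-ol (mixture of C2 epimers)
Conditions: MeMgBr, THF, −78 → 0 °C; then H2O, aq NH4Cl work-up
Reagents that add atoms: methylmagnesium bromide, C[Mg]Br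
Why: Grignard 1,2-addition to an α-substituted enal; the new carbinol centre forms without control and is erased in step 3.

Step 3
Reactants: 5 (4S)-4,8-dimethyl-3-methylidenenon-7-en-2-ol
Product: 6 (S)-4,8-dimethyl-3-methylidenenon-7-en-2-one
Conditions: Dess–Martin periodinane, pyridine, CH2Cl2, 0 °C → rt
Reagents that add atoms: none
Why: Dess–Martin oxidation of a secondary allylic alcohol under pyridine buffering leaves the trisubstituted alkene alone, and the C4–H is cross-conjugated to the enone and so not acidified.

Step 4
Reactants: 6 (S)-4,8-dimethyl-3-methylidenenon-7-en-2-one; 7 tert-butyldimethylsilyl trifluoromethanesulfonate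
Product: 8 (S)-2-(tert-butyldimethylsilyloxy)-3-(6-methylhept-5-en-2-yl)buta-1,3-diene
Conditions: TBSOTf, Et3N, CH2Cl2, 0 °C
Reagents that add atoms: tert-butyldimethylsilyl trifluoromethanesulfonate, CC(C)(C)[Si](C)(C)OS(=O)(=O)C(F)(F)F
Why: Soft enolisation (O-silylation, then amine deprotonation) can remove a proton only from the methyl group, the sole enolisable α-position, giving the cross-conjugated 2-silyloxydiene with the stereocentre untouched.

Step 5
Reactants: 8 (S)-2-(tert-butyldimethylsilyloxy)-3-(6-methylhept-5-en-2-yl)buta-1,3-diene (2.4 equiv); 9 hexa-2,4-diyne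
Product: 11 C4–C4′-linked bis(cyclohexa-1,4-diene) bis(silyl enol ether) with OTBS at C1/C1′ and (S)-6-methylhept-5-en-2-yl at C2/C2′ and CH3 at C5/C5′, via propynyl cyclohexa-1,4-diene mono-adduct 10 (not isolated)
Conditions: CoBr2(dppe) (10 mol %), Zn powder (20 mol %), ZnI2 (20 mol %), CH2Cl2, rt; filtration through Et3N-deactivated silica
Reagents that add atoms: hexa-2,4-diyne, CC#CC#CC
Why: Zinc reduces the divalent cobalt precatalyst CoBr2(dppe) to a monovalent cobalt species (ZnI2 takes up halide and frees coordination sites) that binds the s-cis diene and one triple bond, couples them oxidatively to a cobaltacycle and releases the cyclohexa-1,4-diene by reductive elimination; this is the cobalt-catalysed neutral Diels–Alder reaction known for unactivated alkynes and 1,3-diynes with 2-silyloxy- and 2,3-disubstituted buta-1,3-dienes. Ring A closes by an intermolecular [4+2] annulation that forms C5–C6 and C3–C4 on one triple bond to give enyne 10, and ring A′ closes in the same way on the remaining triple bond, so no endo/exo ring-closure mode is involved. No stereocentre is created, the two C7 centres are remote spectators that are never deprotonated, and the product has no stereoisomers. The step needs the enol-ether terminus C6 to bond to the methyl-bearing alkyne carbon so that oxygen ends para to the C4–C4′ bond; the silyloxy group is the strongest π-donor on the diene and should outweigh the weaker opposing bias of the C2 alkyl group, and the conjugating alkynyl (then cyclohexadienyl) substituent should take the position para to oxygen as aryl groups do with 2-silyloxydienes under this diphosphine. The 2,3-disubstitution keeps the s-cis diene accessible, the diyne has no acidic C–H, the trisubstituted side-chain alkenes are inert to the catalyst, and the ligand on cobalt is the lever if the pairing leaks.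

Step 6
Reactants: 11 bis(cyclohexa-1,4-diene) bis(silyl enol ether)
Product: 12 4,4′-bis(tert-butyldimethylsilyloxy)-2,2′-dimethyl-5,5′-bis[(2S)-6-methylhept-5-en-2-yl]-1,1′-biphenyl
Conditions: DDQ (2.1 equiv), toluene, 0 °C → rt
Reagents that add atoms: none
Why: DDQ dehydrogenation (hydride abstraction from a doubly allylic CH2, then proton loss) aromatises 1,4-cyclohexadienes at or below room temperature, which should be much faster than attack on the benzylic C7–H or the side-chain alkenes; loss of a silyl group along the way would still lead to the phenol.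

Step 7
Reactants: 12 bis(aryl silyl ether)
Product: 13 2,2′-dimethyl-5,5′-bis[(2S)-6-methylhept-5-en-2-yl]-[1,1′-biphenyl]-4,4′-diol (target)
Conditions: TBAF, AcOH, THF, 0 °C → rt
Reagents that add atoms: none
Why: Fluoride cleavage of aryl silyl ethers (Si–F bond formation), buffered with acetic acid so that the electron-rich biphenolate is not exposed to air; nothing else in the molecule is fluoride-sensitive.

**Compound list**
1 | (S)-citronellal | O=CC[C@@H](C)CCC=C(C)C | starting material
2 | formaldehyde | C=O | starting material
3 | (S)-3,7-dimethyl-2-methylideneoct-6-enal | O=CC(=C)[C@@H](C)CCC=C(C)C | intermediate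
4 | methylmagnesium bromide | C[Mg]Br | starting material
5 | (4S)-4,8-dimethyl-3-methylidenenon-7-en-2-ol (C2 epimers) | CC(O)C(=C)[C@@H](C)CCC=C(C)C | intermediate
6 | (S)-4,8-dimethyl-3-methylidenenon-7-en-2-one | CC(=O)C(=C)[C@@H](C)CCC=C(C)C | intermediate
7 | tert-butyldimethylsilyl trifluoromethanesulfonate | CC(C)(C)[Si](C)(C)OS(=O)(=O)C(F)(F)F | starting material
8 | (S)-2-(tert-butyldimethylsilyloxy)-3-(6-methylhept-5-en-2-yl)buta-1,3-diene | C=C(O[Si](C)(C)C(C)(C)C)C(=C)[C@@H](C)CCC=C(C)C | intermediate
9 | hexa-2,4-diyne | CC#CC#CC | starting material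
10 | (S)-1-(tert-butyldimethylsilyloxy)-5-methyl-2-(6-methylhept-5-en-2-yl)-4-(prop-1-ynyl)cyclohexa-1,4-diene (mono-adduct, not isolated) | CC#CC1=C(C)CC(O[Si](C)(C)C(C)(C)C)=C(C1)[C@@H](C)CCC=C(C)C | intermediate
11 | 1,1′-bis(tert-butyldimethylsilyloxy)-5,5′-dimethyl-2,2′-bis[(2S)-6-methylhept-5-en-2-yl]-4,4′-bi(cyclohexa-1,4-diene), rings joined C4–C4′ | CC(C)=CCC[C@H](C)C1=C(O[Si](C)(C)C(C)(C)C)CC(C)=C(C1)C1=C(C)CC(O[Si](C)(C)C(C)(C)C)=C(C1)[C@@H](C)CCC=C(C)C | intermediate
12 | 4,4′-bis(tert-butyldimethylsilyloxy)-2,2′-dimethyl-5,5′-bis[(2S)-6-methylhept-5-en-2-yl]-1,1′-biphenyl | CC(C)=CCC[C@H](C)c1cc(-c2cc([C@@H](C)CCC=C(C)C)c(O[Si](C)(C)C(C)(C)C)cc2C)c(C)cc1O[Si](C)(C)C(C)(C)C | intermediate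
13 | 2,2′-dimethyl-5,5′-bis[(2S)-6-methylhept-5-en-2-yl]-[1,1′-biphenyl]-4,4′-diol | CC(C)=CCC[C@H](C)c1cc(-c2cc([C@@H](C)CCC=C(C)C)c(O)cc2C)c(C)cc1O | target

**Step count**
Total steps: 7. Longest linear sequence: 7 steps, from (S)-citronellal 1 to 13.

**Steps most likely to fail**

Step 5. The second ring closure may stall, because enyne 10 is more hindered than the diyne and can hold cobalt as an ene–yne chelate. The orientation of diene and alkyne may also leak, since the silyloxy and alkyl groups of the diene direct in opposite senses. The fallback sets out from 10 and comes back at 12. The cycloaddition is run with about one equivalent of 8 and stopped at the mono-adduct, which is isolated. DDQ (1 equiv, toluene, 0 °C) should dehydrogenate it to the aryl propyne (S)-tert-butyldimethyl[5-methyl-2-(6-methylhept-5-en-2-yl)-4-(prop-1-ynyl)phenoxy]silane F1. The substitution pattern of this simple arene also shows whether the first ring closed in the required sense. F1 is an ordinary aryl alkyl alkyne, the substrate class in which the aryl group ends para to the silyloxy group. A second [4+2] with 8 under CoBr2(dppe)/Zn/ZnI2 should give the aryl cyclohexa-1,4-diene silyl enol ether F2, and DDQ then gives 12.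

Step 6. Once an arene has formed, DDQ may abstract hydride at the benzylic C7–H, scrambling or destroying the stereocentre. Adventitious hydrolysis of the silyl enol ethers would also leave enones that DDQ aromatises only slowly. The fallback sets out from 11 and comes back at 13. Both silyl enol ethers are cleaved deliberately (TBAF, AcOH, THF, 0 °C) to the bis(β,γ-enone) 3,3′-dimethyl-6,6′-bis[(2S)-6-methylhept-5-en-2-yl]-4,4′-bi(cyclohex-3-en-1-one) F3, a mixture of epimers at the ring carbon α to the ketone. F3 is then dehydrogenated to the biphenol under aerobic palladium catalysis: Pd(TFA)2 (palladium bis(trifluoroacetate), divalent palladium, 5 mol %), 2-(dimethylamino)pyridine, TsOH, O2 (1 atm), DMSO, 80 °C. This oxidant does not abstract benzylic hydride.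

Step 1. Prolonged amine/acid catalysis at 45 °C may move the exocyclic alkene into conjugation as the tetrasubstituted enal, which erases the C3 stereocentre, or may give aldol self-condensation of the aldehyde. The fallback sets out from 1 and comes back at 3. It separates C–C bond formation from alkene formation in a stoichiometric Mannich sequence at room temperature. Dimethylmethylideneammonium iodide and Et3N in CH2Cl2 give the Mannich base (3S)-2-[(dimethylamino)methyl]-3,7-dimethyloct-6-enal F4 (C2 epimers, used crude). MeI converts it to the trimethylammonium iodide of the same aldehyde F5. Aqueous NaHCO3/CH2Cl2 at rt then eliminates trimethylamine to give 3 under non-equilibrating conditions.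

**Further compounds**
F1 | step 5 | (S)-tert-butyldimethyl[5-methyl-2-(6-methylhept-5-en-2-yl)-4-(prop-1-ynyl)phenoxy]silane | CC#Cc1cc([C@@H](C)CCC=C(C)C)c(O[Si](C)(C)C(C)(C)C)cc1C
F2 | step 5 | aryl cyclohexa-1,4-diene silyl enol ether (ring A′ aromatic, ring A as in 11) | CC(C)=CCC[C@H](C)C1=C(O[Si](C)(C)C(C)(C)C)CC(C)=C(C1)c1cc([C@@H](C)CCC=C(C)C)c(O[Si](C)(C)C(C)(C)C)cc1C
F3 | step 6 | 3,3′-dimethyl-6,6′-bis[(2S)-6-methylhept-5-en-2-yl]-4,4′-bi(cyclohex-3-en-1-one) (C6 epimers) | CC(C)=CCC[C@H](C)C1C(=O)CC(C)=C(C1)C1=C(C)CC(=O)C(C1)[C@@H](C)CCC=C(C)C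
F4 | step 1 | (3S)-2-[(dimethylamino)methyl]-3,7-dimethyloct-6-enal (C2 epimers) | CN(C)CC(C=O)[C@@H](C)CCC=C(C)C
F5 | step 1 | [(3S)-2-formyl-3,7-dimethyloct-6-enyl]trimethylammonium iodide (C2 epimers) | C[N+](C)(C)CC(C=O)[C@@H](C)CCC=C(C)C.[I-]
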